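**Plan**
1. Retrosynthetic cuts, in order: C5–OOH with the C4=C15 shift (Schenck ene of a Δ4 alkene); the C3 ester (from a Δ4-3-ketone); C5–C10, which opens rings A and B to one ten-membered ring; C3–C4 of that ring; C7–C8 of the chain.
2. Forward: a C8–C3 aldehyde and a C13–C4 allyl bromide/vinyl iodide are joined at C7–C8, the cyclodecene is closed at C3–C4, and C5–C10 is then formed across it, which creates both six-membered rings in one event.
3. Enabling feature: in the ten-membered ring the 1,1-disubstituted C10=C14 alkene (radical donor after H-atom transfer) and C5, the β-carbon of the C3(=O)–C4(Me)=C5 enone, face each other 1,6 on both sides (C10–C9–C8–C7–C6–C5 and C10–C1–C2–C3–C4–C5).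
4. Helpers: the C3 ketone activates C5 and is kept as the C3 oxygen; the acrylate is masked as its Me2NH adduct for the event and released in step 16.
5. Stereochemistry: C7/C8 from a catalyst-controlled syn chromium allylation; C10 from C7/C8 in the chair-like transannular transition state; C3 from Luche reduction anti to the angular methyl; C5 from singlet-oxygen attack on the α face.

Key step: step 13

Assumption: germacrane/eudesmane numbering is used in the names; the macrocyclic carbinol is a C3 epimer mixture and the amine adducts are C11 epimer mixtures, all of which converge; the ligand enantiomer in step 7 is the one that gives Si-face addition to the aldehyde.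

Step 1
Reactants: 1 3-bromobut-3-en-1-ol; 2 [2-(1,3-dioxolan-2-yl)ethyl]magnesium bromide
Product: 3 5-(1,3-dioxolan-2-yl)-3-methylidenepentan-1-ol
Conditions: 2 (2.3 equiv), NiCl2(dppp) (3 mol %), THF, 0 °C to rt; aq NH4Cl
Reagents that add atoms: none
Why: Kumada–Corriu sp2–sp3 coupling, in which the first equivalent of 2 only forms the inert magnesium alkoxide and the nickel–dppp catalyst couples the 2-bromo-1-alkene with the primary alkyl Grignard reagent to give the 1,1-disubstituted alkene that later serves as the radical precursor.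

Step 2
Reactants: 3 5-(1,3-dioxolan-2-yl)-3-methylidenepentan-1-ol
Product: 4 5-(1,3-dioxolan-2-yl)-3-methylidenepentanal
Conditions: Dess–Martin periodinane, NaHCO3, CH2Cl2, 0 °C; used crude
Reagents that add atoms: none
Why: Buffered Dess–Martin oxidation should give the β,γ-unsaturated aldehyde without moving the alkene into conjugation and without touching the acetal.

Step 3
Reactants: 5 pent-3-yn-1-ol
Product: 7 (E)-4-iodopent-3-en-1-ol, via alkenylzirconocene 6 (not isolated)
Conditions: Cp2Zr(H)Cl (2.3 equiv), THF, rt; then I2, 0 °C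
Reagents that add atoms: iodine II
Why: Hydrozirconation–iodination, in which one equivalent of the Schwartz reagent is consumed by the hydroxyl group, syn addition with excess reagent equilibrates zirconium onto the less hindered methyl-bearing carbon, and iodinolysis with retention gives the (E)-2-iodo-2-alkene.

Step 4
Reactants: 7 (E)-4-iodopent-3-en-1-ol
Product: 8 (E)-4-iodopent-3-enal
Conditions: Dess–Martin periodinane, NaHCO3, CH2Cl2, 0 °C; used crude
Reagents that add atoms: none
Why: Dess–Martin oxidation under neutral conditions should preserve the β,γ position and the geometry of the iodoalkene.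

Step 5
Reactants: 8 (E)-4-iodopent-3-enal; 9 methyl propiolate
Product: 11 methyl (5E)-3-hydroxy-6-iodo-2-methylidenehept-5-enoate (racemic), via vinylalane 10 (not isolated)
Conditions: 9, DIBAL-H, NMO, THF, 0 °C; then 8, 0 °C to rt; Rochelle salt
Reagents that add atoms: none
Why: Vinylalumination (hydroalumination of the propiolate to the α-aluminated acrylate, then carbonyl addition) gives the Morita–Baylis–Hillman-type alcohol within minutes at 0 °C, which avoids the amine base and long reaction time that would isomerize aldehyde 8.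

Step 6
Reactants: 11 methyl (5E)-3-hydroxy-6-iodo-2-methylidenehept-5-enoate
Product: 12 methyl (2Z,5E)-2-(bromomethyl)-6-iodohepta-2,5-dienoate
Conditions: PBr3 (0.4 equiv), Et2O, −10 to 0 °C
Reagents that add atoms: phosphorus tribromide BrP(Br)Br
Why: SN2′ bromination of the Baylis–Hillman alcohol should give the thermodynamically preferred (Z)-2-(bromomethyl)-2-enoate, with the alkyl chain trans to the ester.

Step 7
Reactants: 4 5-(1,3-dioxolan-2-yl)-3-methylidenepentanal; 12 methyl (2Z,5E)-2-(bromomethyl)-6-iodohepta-2,5-dienoate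
Product: 14 methyl 2-[(2E,5R,6R)-10-(1,3-dioxolan-2-yl)-6-hydroxy-2-iodo-8-methylidenedec-2-en-5-yl]prop-2-enoate, via silyl ether 13 (not isolated)
Conditions: CrCl2 (10 mol %), carbazole-bis(oxazoline) ligand (12 mol %), Mn (2 equiv), i-Pr2NEt (0.3 equiv), TMSCl (1.5 equiv), THF, rt; then aq citric acid, 0 °C
Reagents that add atoms: chlorotrimethylsilane C[Si](C)(C)Cl (in 13 only)
Why: Catalytic asymmetric Nozaki–Hiyama–Kishi-type 2-(alkoxycarbonyl)allylation, in which the allylchromium reacts through a closed chair with the C6 chain cis to CH2Cr to give the syn (cis-lactone-type) C7/C8 relationship, the ligand selects the Si face of the aldehyde (8R, hence 7R), the vinyl iodide is inert without nickel, and in-situ O-silylation keeps the γ-oxygen from lactonizing.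

Step 8
Reactants: 14 methyl 2-[(2E,5R,6R)-10-(1,3-dioxolan-2-yl)-6-hydroxy-2-iodo-8-methylidenedec-2-en-5-yl]prop-2-enoate
Product: 15 methyl 2-[(2E,5R,6R)-6-acetoxy-10-(1,3-dioxolan-2-yl)-2-iodo-8-methylidenedec-2-en-5-yl]prop-2-enoate
Conditions: Ac2O, pyridine, DMAP (cat.), CH2Cl2, 0 °C, directly after step 7
Reagents that add atoms: acetic anhydride CC(=O)OC(C)=O
Why: DMAP-catalysed acetylation installs the C8 acetate of the target with retention and permanently blocks lactonization onto the C12 ester.

Step 9
Reactants: 15 methyl 2-[(2E,5R,6R)-6-acetoxy-10-(1,3-dioxolan-2-yl)-2-iodo-8-methylidenedec-2-en-5-yl]prop-2-enoate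
Product: 16 methyl 2-[(2E,5R,6R)-6-acetoxy-2-iodo-8-methylidene-11-oxoundec-2-en-5-yl]prop-2-enoate
Conditions: 1 M aq HCl, THF, rt
Reagents that add atoms: water O
Why: Acid-catalysed acetal hydrolysis frees the C3 aldehyde under conditions that should leave the acetate, the acrylate, the vinyl iodide and the 1,1-disubstituted alkene unchanged.

Step 10
Reactants: 16 methyl 2-[(2E,5R,6R)-6-acetoxy-2-iodo-8-methylidene-11-oxoundec-2-en-5-yl]prop-2-enoate
Product: 17 methyl (4E,7R,8R)-8-acetoxy-3-hydroxygermacra-4,10(14),11(13)-trien-12-oate (C3 epimers)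
Conditions: CrCl2 (8 equiv), NiCl2 (2 mol %), DMSO/THF, rt, syringe-pump addition to 2 mM
Reagents that add atoms: none
Why: Intramolecular Nozaki–Hiyama–Kishi coupling, in which the alkenylchromium formed from the C4 iodide adds to the C3 aldehyde with retention of the (E) geometry and high dilution favours the ten-membered ring, whose C3 configuration is irrelevant because it is oxidized next.

Step 11
Reactants: 17 methyl (4E,7R,8R)-8-acetoxy-3-hydroxygermacra-4,10(14),11(13)-trien-12-oate
Product: 18 methyl (4E,7R,8R)-8-acetoxy-3-oxogermacra-4,10(14),11(13)-trien-12-oate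
Conditions: Dess–Martin periodinane, NaHCO3, CH2Cl2, 0 °C
Reagents that add atoms: none
Why: Dess–Martin oxidation of the allylic alcohol gives the (E)-α-methyl enone that is to act as the radical acceptor.

Step 12
Reactants: 18 methyl (4E,7R,8R)-8-acetoxy-3-oxogermacra-4,10(14),11(13)-trien-12-oate
Product: 19 methyl (4E,7R,8R)-8-acetoxy-13-(dimethylamino)-3-oxogermacra-4,10(14)-dien-12-oate (C11 epimers)
Conditions: Me2NH (2 M in THF, 3 equiv), 0 °C to rt
Reagents that add atoms: dimethylamine CNC
Why: Aza-Michael addition to the unhindered α-methylene ester (the trisubstituted, α-branched ring enone is far slower) masks the second radical acceptor and enlarges the C7 substituent, and the new C11 centre is removed again in step 16.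

Step 13
Reactants: 19 methyl (4E,7R,8R)-8-acetoxy-13-(dimethylamino)-3-oxogermacra-4,10(14)-dien-12-oate
Product: 20 methyl (7R,8R,10R)-8β-acetoxy-13-(dimethylamino)-3-oxoeudesm-4-en-12-oate
Conditions: Co(salen-tBu,tBu)Cl (5 mol %), PhSiH3 (10 mol %), benzene, rt, Ar
Reagents that add atoms: none
Why: Proposed new method: Co(III)–H, generated from the salen complex and the catalytic silane, should deliver H• to C14 of the only electron-rich unhindered alkene, the tertiary nucleophilic C10 radical then adds across the ring to C5, the β-carbon of the C3 enone, and the α-keto radical at C4 returns H5 (directly, or after loss and re-addition of a C15 hydrogen) to Co(II), which regenerates Co–H and the conjugated C4=C5 enone, so that the net process is an isomerization. The closest known reaction types are the cobalt–salen HAT cycloisomerization of dienes and the HAT-initiated Giese cyclization onto enones; the transannular setting and the enone-restoring termination are untested. One bond closes ring B in 6-exo-trig mode (C10 to C5 through C9–C6) and ring A in 6-endo-trig mode (through C1–C3). C10, the only new stereocentre, is set by the chair-like ring-B transition state in which the large C7 CH(CO2Me)CH2NMe2 group is equatorial and the small C8 acetoxy group axial, which places C14 on the β face, syn to the acetoxy group, while C4 and C5 end up sp2. The step needs a single donor alkene, a single acceptor and an endocyclic termination: the amine mask on the acrylate secures the first two, and thermodynamics the third, because a 4(15)-exo enone is itself an HAT acceptor that re-enters as the same C4 radical until the tetrasubstituted enone accumulates, a regiocontrol that a trans-fused saturated ketone would not offer since it enolizes towards C2.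

Step 14
Reactants: 20 methyl (7R,8R,10R)-8β-acetoxy-13-(dimethylamino)-3-oxoeudesm-4-en-12-oate
Product: 21 methyl 8β-acetoxy-13-(dimethylamino)-3β-hydroxyeudesm-4-en-12-oate
Conditions: NaBH4, CeCl3·7H2O, MeOH, −78 to −40 °C
Reagents that add atoms: none
Why: Luche 1,2-reduction, in which hydride should add to C3 from the α face, anti to the axial C10 methyl, to give the pseudo-equatorial 3β-allylic alcohol while the esters are not reduced at low temperature.

Step 15
Reactants: 21 methyl 8β-acetoxy-13-(dimethylamino)-3β-hydroxyeudesm-4-en-12-oate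
Product: 22 methyl 8β-acetoxy-13-(dimethylamino)-3β-(2-methylpropanoyloxy)eudesm-4-en-12-oate
Conditions: (i-PrCO)2O, Et3N, DMAP (cat.), CH2Cl2, 0 °C to rt
Reagents that add atoms: 2-methylpropanoic anhydride CC(C)C(=O)OC(=O)C(C)C
Why: DMAP-catalysed acylation of the unhindered equatorial allylic alcohol installs the isobutyrate with retention at C3.

Step 16
Reactants: 22 methyl 8β-acetoxy-13-(dimethylamino)-3β-(2-methylpropanoyloxy)eudesm-4-en-12-oate
Product: 24 methyl 8β-acetoxy-3β-(2-methylpropanoyloxy)eudesma-4,11(13)-dien-12-oate, via ammonium iodide 23 (not isolated)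
Conditions: MeI (5 equiv), MeCN, rt; then sat. aq NaHCO3, EtOAc, rt
Reagents that add atoms: iodomethane CI (in 23 only)
Why: Quaternization followed by Hofmann-type E1cB loss of trimethylamine from the β-ammonium ester regenerates the α-methylene ester under conditions too mild to affect the allylic isobutyrate or the acetate, and it removes the amine before the photooxygenation.

Step 17
Reactants: 24 methyl 8β-acetoxy-3β-(2-methylpropanoyloxy)eudesma-4,11(13)-dien-12-oate
Product: 25 methyl (3S,5S,7R,8R,10R)-8-acetoxy-5-hydroperoxy-3-(2-methylpropanoyloxy)eudesma-4(15),11(13)-dien-12-oate (3β,5α,8β; the target)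
Conditions: O2, tetraphenylporphyrin (cat.), visible light, CH2Cl2, −20 °C
Reagents that add atoms: dioxygen O=O
Why: Schenck ene reaction, in which singlet oxygen should attack the electron-rich tetrasubstituted C4=C5 bond (the acrylate is inert) on the α face opposite the axial C10 methyl and the 8β-acetoxy group, bond to C5 and abstract a hydrogen from C15, the methyl geminal to the acyloxy-bearing C3, since H3 is deactivated and C6 has no α-axial hydrogen.

**Compound list**
1 | 3-bromobut-3-en-1-ol | C=C(Br)CCO | starting material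
2 | [2-(1,3-dioxolan-2-yl)ethyl]magnesium bromide | Br[Mg]CCC1OCCO1 | starting material
3 | 5-(1,3-dioxolan-2-yl)-3-methylidenepentan-1-ol | OCCC(=C)CCC1OCCO1 | intermediate
4 | 5-(1,3-dioxolan-2-yl)-3-methylidenepentanal | O=CCC(=C)CCC1OCCO1 | intermediate
5 | pent-3-yn-1-ol | CC#CCCO | starting material
6 | (E)-alkenylzirconocene chloride, zirconium on C4, oxygen also bound to zirconocene chloride | C/C(=C\CCO[Zr](Cl)(C1C=CC=C1)C1C=CC=C1)[Zr](Cl)(C1C=CC=C1)C1C=CC=C1 | intermediate
7 | (E)-4-iodopent-3-en-1-ol | C/C(I)=C\CCO | intermediate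
8 | (E)-4-iodopent-3-enal | C/C(I)=C\CC=O | intermediate
9 | methyl propiolate | C#CC(=O)OC | starting material
10 | [1-(methoxycarbonyl)ethenyl]bis(2-methylpropyl)aluminium | C=C(C(=O)OC)[Al](CC(C)C)CC(C)C | intermediate
11 | methyl (5E)-3-hydroxy-6-iodo-2-methylidenehept-5-enoate (racemic) | C=C(C(=O)OC)C(O)C/C=C(\C)I | intermediate
12 | methyl (2Z,5E)-2-(bromomethyl)-6-iodohepta-2,5-dienoate | BrC/C(C(=O)OC)=C\C/C=C(\C)I | intermediate
13 | methyl 2-[(2E,5R,6R)-10-(1,3-dioxolan-2-yl)-2-iodo-8-methylidene-6-(trimethylsilyloxy)dec-2-en-5-yl]prop-2-enoate | C=C(C(=O)OC)[C@@H](C/C=C(\C)I)[C@H](O[Si](C)(C)C)CC(=C)CCC1OCCO1 | intermediate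
14 | methyl 2-[(2E,5R,6R)-10-(1,3-dioxolan-2-yl)-6-hydroxy-2-iodo-8-methylidenedec-2-en-5-yl]prop-2-enoate | C=C(C(=O)OC)[C@@H](C/C=C(\C)I)[C@H](O)CC(=C)CCC1OCCO1 | intermediate
15 | methyl 2-[(2E,5R,6R)-6-acetoxy-10-(1,3-dioxolan-2-yl)-2-iodo-8-methylidenedec-2-en-5-yl]prop-2-enoate | C=C(C(=O)OC)[C@@H](C/C=C(\C)I)[C@H](OC(C)=O)CC(=C)CCC1OCCO1 | intermediate
16 | methyl 2-[(2E,5R,6R)-6-acetoxy-2-iodo-8-methylidene-11-oxoundec-2-en-5-yl]prop-2-enoate | C=C(C(=O)OC)[C@@H](C/C=C(\C)I)[C@H](OC(C)=O)CC(=C)CCC=O | intermediate
17 | methyl (4E,7R,8R)-8-acetoxy-3-hydroxygermacra-4,10(14),11(13)-trien-12-oate (C3 epimers) | C=C(C(=O)OC)[C@H]1C/C=C(\C)C(O)CCC(=C)C[C@H]1OC(C)=O | intermediate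
18 | methyl (4E,7R,8R)-8-acetoxy-3-oxogermacra-4,10(14),11(13)-trien-12-oate | C=C(C(=O)OC)[C@H]1C/C=C(\C)C(=O)CCC(=C)C[C@H]1OC(C)=O | intermediate
19 | methyl (4E,7R,8R)-8-acetoxy-13-(dimethylamino)-3-oxogermacra-4,10(14)-dien-12-oate (C11 epimers) | CN(C)CC(C(=O)OC)[C@H]1C/C=C(\C)C(=O)CCC(=C)C[C@H]1OC(C)=O | intermediate
20 | methyl (7R,8R,10R)-8β-acetoxy-13-(dimethylamino)-3-oxoeudesm-4-en-12-oate | CN(C)CC(C(=O)OC)[C@H]1CC2=C(C)C(=O)CC[C@]2(C)C[C@H]1OC(C)=O | intermediate
21 | methyl 8β-acetoxy-13-(dimethylamino)-3β-hydroxyeudesm-4-en-12-oate | CN(C)CC(C(=O)OC)[C@H]1CC2=C(C)[C@@H](O)CC[C@]2(C)C[C@H]1OC(C)=O | intermediate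
22 | methyl 8β-acetoxy-13-(dimethylamino)-3β-(2-methylpropanoyloxy)eudesm-4-en-12-oate | CN(C)CC(C(=O)OC)[C@H]1CC2=C(C)[C@@H](OC(=O)C(C)C)CC[C@]2(C)C[C@H]1OC(C)=O | intermediate
23 | 13-trimethylammonio iodide of 22 | [I-].C[N+](C)(C)CC(C(=O)OC)[C@H]1CC2=C(C)[C@@H](OC(=O)C(C)C)CC[C@]2(C)C[C@H]1OC(C)=O | intermediate
24 | methyl 8β-acetoxy-3β-(2-methylpropanoyloxy)eudesma-4,11(13)-dien-12-oate | C=C(C(=O)OC)[C@H]1CC2=C(C)[C@@H](OC(=O)C(C)C)CC[C@]2(C)C[C@H]1OC(C)=O | intermediate
25 | methyl (3S,5S,7R,8R,10R)-8-acetoxy-5-hydroperoxy-3-(2-methylpropanoyloxy)eudesma-4(15),11(13)-dien-12-oate | C=C(C(=O)OC)[C@H]1C[C@@]2(OO)C(=C)[C@@H](OC(=O)C(C)C)CC[C@]2(C)C[C@H]1OC(C)=O | target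

**Step count**
Total steps: 17. Longest linear sequence: 15 steps (steps 3 to 17, from pent-3-yn-1-ol).

**Steps most likely to fail**

1. Step 13 (Proposed new method). The chain may break down: the C10 radical may return a hydrogen to cobalt before it cyclizes, which only isomerizes the alkene to unreactive trisubstituted isomers, or the α-keto radical may not be dehydrogenated. The facial preference at C10 is also estimated, not secured. The fallback sets out from 19 and separates bond formation from desaturation with known reactions. Reductive HAT-initiated Giese cyclization (Fe(acac)3, PhSiH3, EtOH/ethylene glycol, 60 °C) should give the trans-fused saturated ketone methyl 8β-acetoxy-13-(dimethylamino)-3-oxo-5αH-eudesman-12-oate F1. IBX in excess (with one equivalent of TFA to protonate the amine, DMSO, 80 °C) should dehydrogenate both α,β positions, whichever enolizes first, to the cross-conjugated dienone methyl 8β-acetoxy-13-(dimethylamino)-3-oxoeudesma-1,4-dien-12-oate F2. Hydrogenation with Wilkinson's catalyst should then saturate only the disubstituted C1=C2 bond, which returns to the route at 20.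

2. Step 10. Closure of the strained (E)-cyclodecenol is slow, so intermolecular coupling and protonolysis of the alkenylchromium may dominate. The fallback sets out from 16 and closes the same bond by palladium-catalysed acylation. Pinnick oxidation should give (6R,7R,9E)-6-acetoxy-10-iodo-7-(3-methoxy-3-oxoprop-1-en-2-yl)-4-methylideneundec-9-enoic acid F3. Iodine–tin exchange with hexamethylditin and Pd(PPh3)4 (acid held as its i-Pr2NEt salt) should give (6R,7R,9E)-6-acetoxy-7-(3-methoxy-3-oxoprop-1-en-2-yl)-4-methylidene-10-(trimethylstannyl)undec-9-enoic acid F4. The Ghosez reagent converts this to the acid chloride (6R,7R,9E)-6-acetoxy-7-(3-methoxy-3-oxoprop-1-en-2-yl)-4-methylidene-10-(trimethylstannyl)undec-9-enoyl chloride F5, which is not isolated. Slow addition of F5 to Pd2(dba)3/tri(2-furyl)phosphine (intramolecular acyl Stille coupling, retention of alkene geometry) should give the enone directly, so the fallback returns at 18 and skips 17.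

3. Step 7. Enantio- or syn-selectivity may erode while the allylchromium equilibrates, and the syn γ-hydroxy ester may lactonize during desilylation. The fallback sets out from 11 and uses a closed allylboration in which the oxygen stays on boron until work-up. Acetylation should give methyl (5E)-3-acetoxy-6-iodo-2-methylidenehept-5-enoate F6. Copper-catalysed SN2′ borylation with B2pin2 should give methyl (2E,5E)-6-iodo-2-[(4,4,5,5-tetramethyl-1,3,2-dioxaborolan-2-yl)methyl]hepta-2,5-dienoate F7, in which the chain is cis to CH2B. Chiral phosphoric acid-catalysed allylboration of 4 (acid enantiomer chosen for Si-face addition) through the chair transition state should give the syn adduct, which returns to the route at 14.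

**Further compounds**
F1 | step 13 | methyl 8β-acetoxy-13-(dimethylamino)-3-oxo-5αH-eudesman-12-oate (4α-methyl) | CN(C)CC(C(=O)OC)[C@H]1C[C@H]2[C@H](C)C(=O)CC[C@]2(C)C[C@H]1OC(C)=O
F2 | step 13 | methyl 8β-acetoxy-13-(dimethylamino)-3-oxoeudesma-1,4-dien-12-oate | CN(C)CC(C(=O)OC)[C@H]1CC2=C(C)C(=O)C=C[C@]2(C)C[C@H]1OC(C)=O
F3 | step 10 | (6R,7R,9E)-6-acetoxy-10-iodo-7-(3-methoxy-3-oxoprop-1-en-2-yl)-4-methylideneundec-9-enoic acid | C=C(C(=O)OC)[C@@H](C/C=C(\C)I)[C@H](OC(C)=O)CC(=C)CCC(=O)O
F4 | step 10 | (6R,7R,9E)-6-acetoxy-7-(3-methoxy-3-oxoprop-1-en-2-yl)-4-methylidene-10-(trimethylstannyl)undec-9-enoic acid | C=C(C(=O)OC)[C@@H](C/C=C(\C)[Sn](C)(C)C)[C@H](OC(C)=O)CC(=C)CCC(=O)O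
F5 | step 10 | (6R,7R,9E)-6-acetoxy-7-(3-methoxy-3-oxoprop-1-en-2-yl)-4-methylidene-10-(trimethylstannyl)undec-9-enoyl chloride | C=C(C(=O)OC)[C@@H](C/C=C(\C)[Sn](C)(C)C)[C@H](OC(C)=O)CC(=C)CCC(=O)Cl
F6 | step 7 | methyl (5E)-3-acetoxy-6-iodo-2-methylidenehept-5-enoate (racemic) | C=C(C(=O)OC)C(OC(C)=O)C/C=C(\C)I
F7 | step 7 | methyl (2E,5E)-6-iodo-2-[(4,4,5,5-tetramethyl-1,3,2-dioxaborolan-2-yl)methyl]hepta-2,5-dienoate | CC1(C)OB(C/C(C(=O)OC)=C\C/C=C(\C)I)OC1(C)C
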